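## Retrosynthetic overview

1. The target comes from selective O‑7 acetylation of the 6β,7β,13‑triol. The 6β‑OH (enolate hydroxylation) and 7β‑OH (hydride reduction) are both placed on a 7‑oxo‑halim‑5(10)‑ene under control of the 8α‑methyl group.
2. The 7‑oxo‑halim‑5(10)‑ene comes from a labd‑8‑en‑7α‑ol in one anodic, bromide‑mediated cascade. The 10β‑methyl shifts to C9 (key C9–CH3 bond, C9 quaternary centre, C5=C10 alkene), then H‑7 shifts to C8 (sets C8, unveils the ketone).
3. The labd‑8‑en‑7α‑ol comes from a labd‑7‑ene by dye‑sensitised photooxygenation (Schenck ene). This places the C7 oxygen that ends as the acetate oxygen.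
4. The labd‑7‑ene comes from (−)‑sclareol by O‑13 silylation, dehydration of 8‑OH and Co–H alkene isomerisation. C13 and the methyl that becomes the C9 methyl are bought.
5. No ring is formed. Rings A and B come intact from sclareol; ring B is only re‑cut (methyl shift) and oxygenated.

Assumption: labdane/halimane numbering (C‑1 to C‑20) is used, with α/β as in the usual drawing. Labdane names carry the sclareol ring stereochemistry (5αH, 9αH, 10β‑CH3). All halimane names carry 9β‑CH3 (C‑20) and the side chain 9α; "8βH" means the C‑17 methyl is α. TBSO = tert‑butyldimethylsilyloxy.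

## Route

Step 1
Reactants: 1 (−)‑sclareol, (13R)‑labd‑14‑ene‑8α,13‑diol
Product: 2 (13R)‑13‑(TBSO)labd‑14‑en‑8α‑ol
Conditions: TBSOTf (1.05 equiv), 2,6‑lutidine, CH2Cl2, −78 to 0 °C
Reagents that add atoms: tert‑butyldimethylsilyl triflate, CC(C)(C)[Si](C)(C)OS(=O)(=O)C(F)(F)F
Why: The side‑chain carbinol is the less hindered of the two tertiary alcohols (the ring 8α‑OH is flanked by C9 and the C10 methyl), so one equivalent of silyl triflate should silylate O‑13 only; silyl ether protection, no stereocentre touched.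

Step 2
Reactants: 2 (13R)‑13‑(TBSO)labd‑14‑en‑8α‑ol
Product: 4 (13R)‑13‑(TBSO)labda‑8(17),14‑diene, via chlorosulfite ester 3 (not isolated)
Conditions: SOCl2 (1.5 equiv), pyridine, CH2Cl2, −78 to 0 °C
Reagents that add atoms: none
Why: The equatorial 8α‑chlorosulfite has no antiperiplanar ring hydrogen, so pyridine‑mediated E2 elimination takes a C17 hydrogen and gives mainly the exocyclic alkene; SOCl2/pyridine dehydration of a tertiary alcohol.

Step 3
Reactants: 4 (13R)‑13‑(TBSO)labda‑8(17),14‑diene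
Product: 5 (13R)‑13‑(TBSO)labda‑7,14‑diene
Conditions: chloro[N,N′‑ethylenebis(3,5‑di‑tert‑butylsalicylideneiminato)]cobalt (3 mol%), PhSiH3 (6 mol%), benzene, 23 °C
Reagents that add atoms: none
Why: Reversible hydrogen‑atom transfer from a cobalt hydride to the 1,1‑disubstituted alkene gives the tertiary C8 radical, which gives back a hydrogen from the accessible C7 methylene to form the trisubstituted ring alkene; the vinyl group has no allylic hydrogen and cannot move, and any Δ7 isomer already present from step 2 is the same product; metal‑hydride hydrogen‑atom‑transfer alkene isomerisation.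

Step 4
Reactants: 5 (13R)‑13‑(TBSO)labda‑7,14‑diene
Product: 7 (13R)‑13‑(TBSO)labda‑8,14‑dien‑7α‑ol, via allylic hydroperoxide 6 (not isolated)
Conditions: O2, tetraphenylporphyrin (0.5 mol%), white LEDs, CH2Cl2, 0 °C; then PPh3 (1.2 equiv), 0 to 23 °C
Reagents that add atoms: dioxygen, O=O
Why: Singlet oxygen adds to the open α face at C7 (the β face lies under the C10 methyl) and abstracts the pseudo‑axial 9α‑hydrogen on the disubstituted side of the alkene (cis effect), which sets C7 as 7α‑O and moves the alkene to C8=C9; Schenck ene reaction, then phosphine reduction of the hydroperoxide.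

Step 5
Reactants: 7 (13R)‑13‑(TBSO)labda‑8,14‑dien‑7α‑ol
Product: 9 (13R)‑13‑(TBSO)‑8βH‑halima‑5(10),14‑dien‑7‑one, via cis‑bromohydrin 8 (not isolated)
Conditions: undivided cell, reticulated vitreous carbon anode, platinum cathode, constant current 2 mA cm−2 (2.1 F mol−1), Bu4NBr (0.3 equiv), Bu4NPF6 (0.1 M), 2,4,6‑collidine (2.5 equiv), CH2Cl2–(CF3)2CHOH 19:1, 0 to 23 °C
Reagents that add atoms: none
Why: Proposed new method: bromide is oxidised at the anode to a Br+ equivalent that forms the α‑face bromonium ion of the electron‑rich tetrasubstituted C8=C9 alkene (the vinyl group is far less reactive and the steady‑state bromine concentration is low); ring opening at C9 is driven by antiperiplanar shift of the axial 10β‑methyl group to the β face of C9 (Westphalen‑type 1,2‑shift, forming the C9 quaternary stereocentre with the side chain α), and H‑5 is lost to give the C5=C10 alkene and cis‑bromohydrin 8; because a cis‑bromohydrin cannot close to an epoxide, the tertiary C8–Br bond then ionises with antiperiplanar 1,2‑shift of H‑7β to the β face of C8 (semipinacol, setting the 8α‑methyl/8βH centre stereospecifically), releasing the ketone and bromide, which returns to the anode while the two protons are reduced at the cathode; the closest known reaction types are halide‑mediated electrochemical semipinacol rearrangements of allylic alcohols, halonium‑induced Wagner–Meerwein shifts and the hydride shift of cis‑halohydrins to ketones, and the tandem methyl‑shift/hydride‑shift version on a labdane allylic alcohol is new.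

Step 6
Reactants: 9 (13R)‑13‑(TBSO)‑8βH‑halima‑5(10),14‑dien‑7‑one
Product: 11 (13R)‑6β‑hydroxy‑13‑(TBSO)‑8βH‑halima‑5(10),14‑dien‑7‑one, via lithium dienolate 10 (not isolated)
Conditions: LiN(iPr)2 (1.2 equiv), THF, −78 °C; MoO5·py·HMPA (1.5 equiv), −78 to −40 °C; aq. Na2SO3 at −40 °C
Reagents that add atoms: oxodiperoxymolybdenum–pyridine–hexamethylphosphoric triamide (MoO5·py·HMPA), O=[Mo]12(OO1)OO2.c1ccncc1.CN(C)P(=O)(N(C)C)N(C)C
Why: Kinetic deprotonation at the doubly activated C6 (α to C=O and allylic) gives the conjugated dienolate without touching C8, and the peroxomolybdenum reagent attacks C6 from the β face, trans to the 8α‑methyl group (axial attack, trans‑2,6 product), so that the new C6–O bond is pseudo‑axial and clear of the C4 gem‑dimethyl group (A1,3 strain); enolate hydroxylation (Vedejs).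

Step 7
Reactants: 11 (13R)‑6β‑hydroxy‑13‑(TBSO)‑8βH‑halima‑5(10),14‑dien‑7‑one
Product: 12 (13R)‑13‑(TBSO)‑8βH‑halima‑5(10),14‑diene‑6β,7β‑diol
Conditions: NaBH4, CeCl3·7H2O, MeOH–THF, −78 to −40 °C (11 used at once, without storage)
Reagents that add atoms: none
Why: The small hydride attacks C7 anti to the pseudo‑axial C6–O bond (Felkin–Anh, axial attack) to give the equatorial 7β‑alcohol, which is also the more stable epimer because a 7α‑OH would be syn‑axial to the 9α side chain; Luche‑type borohydride reduction of an α‑hydroxy ketone to the cis‑diol.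

Step 8
Reactants: 12 (13R)‑13‑(TBSO)‑8βH‑halima‑5(10),14‑diene‑6β,7β‑diol
Product: 13 (13R)‑8βH‑halima‑5(10),14‑diene‑6β,7β,13‑triol
Conditions: Bu4NF, THF, 50 °C
Reagents that add atoms: none
Why: Fluoride cleaves the Si–O bond of the tertiary silyl ether without affecting the diol or the alkenes; fluoride desilylation.

Step 9
Reactants: 13 (13R)‑8βH‑halima‑5(10),14‑diene‑6β,7β,13‑triol
Product: 14 (13R)‑7β‑acetoxy‑8βH‑halima‑5(10),14‑diene‑6β,13‑diol (CNP0126002.3)
Conditions: Ac2O (1.1 equiv), pyridine, 0 °C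
Reagents that add atoms: acetic anhydride, CC(=O)OC(C)=O
Why: Only the equatorial secondary 7‑OH is accessible (6β‑OH is pseudo‑axial and pressed against the C4 gem‑dimethyl group, 13‑OH is tertiary), so one equivalent of anhydride gives the 7‑monoacetate; selective O‑acylation.

## Compound list

1 | (−)‑sclareol, (13R)‑labd‑14‑ene‑8α,13‑diol | C=C[C@](C)(O)CC[C@@H]1[C@@]2(C)CCCC(C)(C)[C@@H]2CC[C@@]1(C)O | starting material
2 | (13R)‑13‑(tert‑butyldimethylsilyloxy)labd‑14‑en‑8α‑ol | C=C[C@](C)(O[Si](C)(C)C(C)(C)C)CC[C@@H]1[C@@]2(C)CCCC(C)(C)[C@@H]2CC[C@@]1(C)O | intermediate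
3 | (13R)‑13‑(tert‑butyldimethylsilyloxy)labd‑14‑en‑8α‑yl chlorosulfite | C=C[C@](C)(O[Si](C)(C)C(C)(C)C)CC[C@@H]1[C@@]2(C)CCCC(C)(C)[C@@H]2CC[C@@]1(C)OS(=O)Cl | intermediate (not isolated)
4 | (13R)‑13‑(tert‑butyldimethylsilyloxy)labda‑8(17),14‑diene | C=C[C@](C)(O[Si](C)(C)C(C)(C)C)CC[C@@H]1[C@@]2(C)CCCC(C)(C)[C@@H]2CCC1=C | intermediate
5 | (13R)‑13‑(tert‑butyldimethylsilyloxy)labda‑7,14‑diene | C=C[C@](C)(O[Si](C)(C)C(C)(C)C)CC[C@@H]1[C@@]2(C)CCCC(C)(C)[C@@H]2CC=C1C | intermediate
6 | (13R)‑13‑(tert‑butyldimethylsilyloxy)labda‑8,14‑dien‑7α‑yl hydroperoxide | C=C[C@](C)(O[Si](C)(C)C(C)(C)C)CCC1=C(C)[C@H](OO)C[C@H]2C(C)(C)CCC[C@]12C | intermediate (not isolated)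
7 | (13R)‑13‑(tert‑butyldimethylsilyloxy)labda‑8,14‑dien‑7α‑ol | C=C[C@](C)(O[Si](C)(C)C(C)(C)C)CCC1=C(C)[C@H](O)C[C@H]2C(C)(C)CCC[C@]12C | intermediate
8 | (13R)‑8α‑bromo‑13‑(tert‑butyldimethylsilyloxy)halima‑5(10),14‑dien‑7α‑ol (C‑17 methyl β) | C=C[C@](C)(O[Si](C)(C)C(C)(C)C)CC[C@@]1(C)C2=C(C[C@@H](O)[C@@]1(C)Br)C(C)(C)CCC2 | intermediate (not isolated)
9 | (13R)‑13‑(tert‑butyldimethylsilyloxy)‑8βH‑halima‑5(10),14‑dien‑7‑one | C=C[C@](C)(O[Si](C)(C)C(C)(C)C)CC[C@@]1(C)C2=C(CC(=O)[C@H]1C)C(C)(C)CCC2 | intermediate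
10 | lithium 5(10),6‑dienolate of 9 | C=C[C@](C)(O[Si](C)(C)C(C)(C)C)CC[C@@]1(C)C2=C(C=C([O-])[C@H]1C)C(C)(C)CCC2.[Li+] | intermediate (not isolated)
11 | (13R)‑6β‑hydroxy‑13‑(tert‑butyldimethylsilyloxy)‑8βH‑halima‑5(10),14‑dien‑7‑one | C=C[C@](C)(O[Si](C)(C)C(C)(C)C)CC[C@@]1(C)C2=C([C@H](O)C(=O)[C@H]1C)C(C)(C)CCC2 | intermediate
12 | (13R)‑13‑(tert‑butyldimethylsilyloxy)‑8βH‑halima‑5(10),14‑diene‑6β,7β‑diol | C=C[C@](C)(O[Si](C)(C)C(C)(C)C)CC[C@@]1(C)C2=C([C@H](O)[C@H](O)[C@H]1C)C(C)(C)CCC2 | intermediate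
13 | (13R)‑8βH‑halima‑5(10),14‑diene‑6β,7β,13‑triol | C=C[C@](C)(O)CC[C@@]1(C)C2=C([C@H](O)[C@H](O)[C@H]1C)C(C)(C)CCC2 | intermediate
14 | (13R)‑7β‑acetoxy‑8βH‑halima‑5(10),14‑diene‑6β,13‑diol; (1S,2R,3S,4R)‑1‑hydroxy‑4‑[(3R)‑3‑hydroxy‑3‑methylpent‑4‑en‑1‑yl]‑3,4,8,8‑tetramethyl‑1,2,3,4,5,6,7,8‑octahydronaphthalen‑2‑yl acetate | C=C[C@](C)(O)CC[C@@]1(C)C2=C([C@H](O)[C@H](OC(C)=O)[C@H]1C)C(C)(C)CCC2 | target

## Step count and risks

Total step count: 9. Longest linear sequence: 9 (fully linear from sclareol).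

Steps most likely to fail:

**Step 5 (the new electrochemical cascade).** Risks are bromination of the product enol or the new C5=C10 alkene near the end point, loss of H‑1 instead of H‑5, and E1 loss of HBr from 8 instead of the hydride shift. The fallback sets out from 7 and comes back at 9, using known acid chemistry. Epoxidise 7 with t‑BuOOH and catalytic VO(acac)2 (CH2Cl2, 0 °C; directed to the α face by the pseudo‑axial 7α‑OH) to (13R)‑13‑(TBSO)‑8α,9α‑epoxylabd‑14‑en‑7α‑ol F1. Treat it with BF3·OEt2 (CH2Cl2, −78 °C), so that the epoxide opens at C9 with the same antiperiplanar 10β‑methyl shift and loss of H‑5, giving (13R)‑13‑(TBSO)halima‑5(10),14‑diene‑7α,8α‑diol F2. Pinacol rearrangement of this cis‑diol (catalytic TsOH·H2O, benzene, 23 °C, short contact) ionises the tertiary C8–O bond with shift of H‑7β and gives ketone 9.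

**Step 7 (facial selectivity of the ketone reduction, on a base‑ and acid‑labile α‑ketol).** The axial 9α side chain opposes the attack that the C6–O bond favours, and 11 can isomerise to the conjugated 7‑hydroxy‑6‑ketone. The fallback sets out from 9 and comes back at 12, placing both oxygens at once by cis‑dihydroxylation, so it also bypasses step 6. Condense 9 with TsNHNH2 (MeOH, 23 °C) to (13R)‑13‑(TBSO)‑8βH‑halima‑5(10),14‑dien‑7‑one p‑toluenesulfonylhydrazone F3. Shapiro reaction (LiN(iPr)2, 2.5 equiv, THF, −78 to 0 °C, then H2O) removes a C6 hydrogen and expels sulfinate and N2 to give (13R)‑13‑(TBSO)‑8βH‑halima‑5(10),6,14‑triene F4. OsO4 (2 mol%) with N‑methylmorpholine N‑oxide (acetone–H2O, 0 °C) dihydroxylates the cis‑disubstituted C6=C7 end of the ring diene from the β face, anti to the 8α‑methyl group and the 9α side chain, and gives diol 12.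

**Step 4 (regiochemistry of the ene reaction).** Abstraction of a C17 hydrogen would give the 7α‑hydroperoxy‑8(17)‑ene instead, and any Δ8 alkene carried over from step 3 gives other hydroperoxides.

## Further compounds

F1 | step 5 | (13R)‑13‑(TBSO)‑8α,9α‑epoxylabd‑14‑en‑7α‑ol | C=C[C@](C)(O[Si](C)(C)C(C)(C)C)CC[C@@]12O[C@]1(C)[C@H](O)C[C@H]3C(C)(C)CCC[C@]23C
F2 | step 5 | (13R)‑13‑(TBSO)halima‑5(10),14‑diene‑7α,8α‑diol | C=C[C@](C)(O[Si](C)(C)C(C)(C)C)CC[C@@]1(C)C2=C(C[C@@H](O)[C@@]1(C)O)C(C)(C)CCC2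
F3 | step 7 | (13R)‑13‑(TBSO)‑8βH‑halima‑5(10),14‑dien‑7‑one p‑toluenesulfonylhydrazone | C=C[C@](C)(O[Si](C)(C)C(C)(C)C)CC[C@@]1(C)C2=C(CC(=NNS(=O)(=O)c3ccc(C)cc3)[C@H]1C)C(C)(C)CCC2
F4 | step 7 | (13R)‑13‑(TBSO)‑8βH‑halima‑5(10),6,14‑triene | C=C[C@](C)(O[Si](C)(C)C(C)(C)C)CC[C@@]1(C)C2=C(C=C[C@H]1C)C(C)(C)CCC2
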